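**The question.** Decide how to sample the next flask, given how the ratio of isomer of the product A to target moves between 40 s and 4.0 h.

| flask | substrate | remark | time |
|---|---|---|---|
| blue | 0.0067 M | run made earlier |  |
| red | 0.015 M | run made earlier |  |
| flask | 0.010 M |  | 4.0 h |

1. ratio of isomer of the product A to target at 40 s
2. ratio of isomer of the product A to target at 12 min
3. ratio of isomer of the product A to target at 4.0 h
4. which of isomer of the product A and target there is more of at 4.0 h

| run | time / h | isomer of the product A / % | target / % |
|---|---|---|---|
| blue | 0.667 | 37.7 | 23.5 |
| blue | 1.33 | 53.9 | 19.9 |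
| blue | 2.00 | 64.3 | 15.8 |
| blue | 3.00 | 73.0 | 12.1 |
| blue | 4.00 | 78.0 | 10.1 |
| blue | 5.00 | 80.2 | 8.9 |
| red | 0.250 | 17.5 | 20.3 |
| red | 0.667 | 37.2 | 23.1 |
| red | 1.33 | 54.2 | 20.0 |
| red | 2.00 | 64.4 | 15.8 |
| red | 3.00 | 72.9 | 11.6 |
| red | 4.00 | 77.7 | 9.8 |
| red | 5.00 | 80.6 | 8.5 |

(scatter of a reading: 0.3 percentage points)

- what was read earlier has a scatter of 0.3 percentage points, one standard deviation
- steps that have been proposed: target <-> isomer of the product B; other conformer -> isomer of the product A; target <-> isomer of the product A; substrate -> target; substrate <-> other conformer

**Charge kept.** Leave the charge at 0.010 M, between the blue and red charges. At 4.00 h the blue run reads a ratio of 7.72 and the red run 7.93, so fractions of the charge carry over to this flask, and the late ratio can be read from them.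

**Sample added.** Add a sample at 40 s, because the earliest reading, at 0.250 h, stands 1.35 decades later. Go to logarithms. The red ratio climbs from 0.862 at 0.250 h to 1.61 at 0.667 h, a decade slope, the decades of ratio gained per decade of time, of 0.637. Carried back, that slope gives my 0.748 at 12 min and 0.119 at 40 s. But the proposed steps put isomer of the product A two steps from the substrate and target one, so the slope tends to one at the start, which gives 0.0383. My range at 40 s therefore runs from 0.0383 to 0.119.

**The forecast.** The forecast gives 0.5 (range 0.25 to 0.7) at 40 s, 0.78 at 12 min and 7.8 at 4.0 h, with isomer of the product A ahead, and it warns that “an unresolved conformer lag could lower it”. Its early value stands higher than my upper end.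

**The result.** The flask gives 0.0419, 0.722 and 7.73, with isomer of the product A ahead.

    target ⇌ isomer of the product B (K = 1.20, k = 0.00300 s⁻¹)
    other conformer → isomer of the product A (k = 0.00120 s⁻¹)
    target ⇌ isomer of the product A (K = 11.0, k = 3.20 × 10⁻⁴ s⁻¹)
    substrate → target (k = 8.30 × 10⁻⁴ s⁻¹)
    substrate ⇌ other conformer (K = 0.360, k = 0.00120 s⁻¹)

**Conformer lag.** Between 40 s and 12 min the flask's decade slope is 0.985, steeper than the 0.637 of the red readings. The relaxation half-life of substrate and other conformer by that step alone, 2.55 min, is longer than 40 s. Take away the passing of substrate into other conformer, both ways, and the flask ratio at 40 s falls from 0.0419 to 0.00657, so part of the early isomer of the product A comes by that route. Carried back with the slope 0.637, the red readings give 0.119 at 40 s, and the neighbour flask charged with 0.0040 M stands lower, at 0.0419.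

Readings and results stem from a simulated flask from invented constants.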